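The numbers in the tables were computed with constants of no real substance, noise included.

In a one-step world you watch one time constant and wait for the scarcer partner to end the curve. This flask runs a catalyst cycle with leaks, so you need a count as well as a clock.

- west: starting material 0.40 M; reagent 0.28 M; free catalyst 0.31 mM; the very flask that is asked about, followed so far
- flask: starting material 0.40 M; reagent 0.280 M; free catalyst 0.31 mM; time 15 d

west run (percent of the starting material charged)

| time / d | target / % | starting material / % |
|---|---|---|
| 0.250 | 5.9 | 93.4 |
| 0.625 | 14.3 | 84.4 |
| 1.25 | 27.3 | 69.0 |
| 2.08 | 39.6 | 49.8 |
| 2.50 | 43.0 | 41.1 |

(each reading ± 0.3 percentage points)

- in percentages every species weighs as the starting material in it: one side product counts as two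
- steps thought possible: starting material + free catalyst <-> catalyst intermediate A; reagent + catalyst intermediate A -> catalyst intermediate B; catalyst intermediate B <-> catalyst intermediate C; catalyst intermediate C -> free catalyst + target; starting material + target -> side product; target + free catalyst <-> isomer of the product + free catalyst

- time, not beyond 15 d, at which the flask holds most target
- the amount of target, in percent of the starting material charged, at that time

Each target leaves the cycle having taken one reagent. Isomer of the product is a changed target, and side product holds one target plus one more starting material. So define the reagent budget as starting [reagent] over starting [starting material]: 70.0 %. Reagent is the limiting reagent, being less than starting material. By the listed steps, target plus isomer plus the side product's percentage over two stays within the budget.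

Here are two ways to the stop. First, the target readings: the daily gain falls from 0.148 /d to 0.0810 /d of the charge. A straight line through those gains reaches zero at 3.04 d.

Second, the budget: at 2.50 d the starting material lost leaves 11.1 % of it. At the latest loss of 0.207 /d, this estimate of the end comes out at 3.04 d. Side product takes a second starting material without reagent, so this clock may read early.

The two use different readings and agree. I commit to about 3.04 d and 44.6 %.

The forecast says 2.9 d and 44.5 %, a little earlier than mine: “Reagent is only 70% of the charge, and about 59% is already used at 2.5 d, so it runs out near 3 d.”

The flask gives 2.78 d and 44.3 %.

    starting material + free catalyst ⇌ catalyst intermediate A (K = 12.0 /M, k = 89.0 /M/min)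
    reagent + catalyst intermediate A → catalyst intermediate B (k = 9.00 /M/min)
    catalyst intermediate B ⇌ catalyst intermediate C (K = 1.20, k = 1.60 /min)
    catalyst intermediate C → free catalyst + target (k = 0.540 /min)
    starting material + target → side product (k = 1.80 × 10⁻⁴ /M/min)
    target + free catalyst ⇌ isomer of the product + free catalyst, rate k6*[free catalyst]*[target] forward; the back reaction follows from the equilibrium constant (K = 26.0, k = 3.30 /M/min)

At that peak, earlier than my reckoning, reagent still stands at 15.7 % of its own charge. At 15.0 d this flask has reagent at 0 %, and target, isomer and the side product's percentage over two sum to 70.0 %, against the budget of 70.0 %. At that same time the isomer step (forward rate alone) uses target 31 times as fast as the side-product step, and isomer holds 60.1 %. A neighbouring flask shows a peak far from the forecast's: with 1.0 M of starting material the budget is 28.0 %, the peak is lower at 17.5 %, and the same sum at 15.0 d is 28.0 %.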